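**Plan**

- Numbering and feature: ring A has C1 (OH), C2 and C4 (Br), C6 (ether O); ring B has C1' (ether O), C2' (H), C3', C4', C5' (Br), C6' (OH). In ring B the hydroxyl carbon C6' lies between C1' and C5', so with a carboxyl on C5' ring B is a 3-aryloxysalicylate: an acetoacetate three-carbon unit (C5'-C6'-C1') joined to a malonaldehyde three-carbon unit (C2'-C3'-C4').
- Retrosynthesis: the five C-Br bonds are cut first (C2, C4, C3' by phenol-directed bromination; C5' by ipso bromodecarboxylation; C4' by carboxylate-directed lithiation). Ring B is then cut at C1'-C2' and C4'-C5', and last the sp3 C-O bond between the ring A phenol oxygen and C4 of the acetoacetate.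
- Forward: the ring A phenol is O-alkylated, the keto ester becomes its bis(silyloxy)diene, ring B is closed in one operation with a malonaldehyde bis(acetal), and the bromines enter in two operations (one by lithiation, four by Br2).
- Stereochemistry: the target has no stereocentre and no stereogenic double bond; enol ether geometry and the stereocentres of the open-chain adduct vanish on aromatisation.

Key step: step 4

Remark on the chemistry: electrophilic bromination is not expected to reach C4' selectively. It is meta to the hydroxyl and, once both rings are dibrominated, equivalent to C3 of ring A. The C4' bromine is therefore placed by carboxylate-directed lithiation while the carboxyl is still on C5'. Silyl enol ethers 5 and 7 are taken as E/Z mixtures.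

**Route**

Step 1
Reactants: 1 guaiacol (2-methoxyphenol); 2 methyl 4-chloroacetoacetate (methyl 4-chloro-3-oxobutanoate)
Product: 4 methyl 4-(2-methoxyphenoxy)-3-oxobutanoate, via sodium 2-methoxyphenoxide 3 (not isolated)
Conditions: NaH (2.1 equiv), THF, 0 → 20 °C; aq HCl work-up
Reagents that add atoms: none
Why: Williamson ether synthesis, in which the phenoxide displaces the primary chloride next to the ketone (SN2) while the second equivalent of NaH holds the β-keto ester as its sodium enolate and so suppresses self-condensation.

Step 2
Reactants: 4 methyl 4-(2-methoxyphenoxy)-3-oxobutanoate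
Product: 5 methyl 4-(2-methoxyphenoxy)-3-(trimethylsilyloxy)but-2-enoate (E/Z mixture)
Conditions: Me3SiCl, Et3N, toluene, 20 °C
Reagents that add atoms: chlorotrimethylsilane, C[Si](C)(C)Cl
Why: Soft enolisation of the β-keto ester by Et3N and O-silylation by Me3SiCl give the ester-conjugated silyl enol ether (silyl enol ether formation), the usual first stage of 1,3-bis(silyloxy)diene synthesis.

Step 3
Reactants: 5 methyl 4-(2-methoxyphenoxy)-3-(trimethylsilyloxy)but-2-enoate
Product: 7 1-methoxy-4-(2-methoxyphenoxy)-1,3-bis(trimethylsilyloxy)buta-1,3-diene (E/Z mixture), via lithium dienolate 6 (not isolated)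
Conditions: LiN(i-Pr)2 (LDA), THF, −78 °C; Me3SiCl, −78 → 20 °C
Reagents that add atoms: chlorotrimethylsilane, C[Si](C)(C)Cl
Why: Kinetic γ-deprotonation at the aryloxy-bearing CH2 gives the extended ester dienolate, which Me3SiCl traps on oxygen (O-silylation of an ester enolate to a silyl ketene acetal).

Step 4
Reactants: 7 1-methoxy-4-(2-methoxyphenoxy)-1,3-bis(trimethylsilyloxy)buta-1,3-diene; 8 1,1,3,3-tetramethoxypropane
Product: 10 methyl 2-hydroxy-3-(2-methoxyphenoxy)benzoate, via open-chain Mukaiyama adduct 9 (not isolated)
Conditions: TiCl4 (1 equiv), CH2Cl2, −78 → 20 °C; aq HCl work-up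
Reagents that add atoms: none
Why: TiCl4 ionises one acetal of 8 to a methoxycarbenium ion, which is attacked by the terminal, aryloxy-bearing carbon of diene 7 (future C1') in a vinylogous Mukaiyama-type addition that forms C1'-C2' and leaves the β-keto ester as its silyl or titanium enolate 9. Ionisation of the second acetal then lets the enolate carbon between the two carbonyls (future C5') attack the new methoxycarbenium ion, forming C4'-C5' and closing ring B by a 6-(enolendo)-exo-trig Mukaiyama aldol-type cyclisation. Two eliminations of methanol and enolisation of the ring ketone aromatise the ring to the hydrogen-bonded salicylate, which is the thermodynamic sink. The closest known reaction type is the formal [3+3] cyclocondensation of 1,3-bis(silyloxy)dienes with malonaldehyde bis(acetals), which is established for 4-aryloxy dienes. No stereocentre is formed that survives. The step needs the aryloxy carbon to end next to the hydroxyl carbon with the ester on the other side, and this is secured by connectivity: the two nucleophilic carbons of the acetoacetate unit flank the former ketone carbon and the dielectrophile is symmetrical, so either order of attack gives the same arene.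

Step 5
Reactants: 10 methyl 2-hydroxy-3-(2-methoxyphenoxy)benzoate
Product: 12 2-methoxy-3-(2-methoxyphenoxy)benzoic acid, via methyl ether ester 11 (not isolated)
Conditions: MeI, K2CO3, DMF, 50 °C; then aq NaOH, 70 °C; HCl to pH 2
Reagents that add atoms: iodomethane, CI; sodium hydroxide, [Na+].[OH-]
Why: Williamson O-methylation of the salicylate hydroxyl followed in the same flask by ester saponification (acyl-oxygen cleavage); the methyl ether masks the phenol for the lithiation and is removed later together with the ring A methyl ether.

Step 6
Reactants: 12 2-methoxy-3-(2-methoxyphenoxy)benzoic acid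
Product: 14 6-bromo-2-methoxy-3-(2-methoxyphenoxy)benzoic acid, via dilithio benzoate 13 (not isolated)
Conditions: s-BuLi (2.2 equiv), TMEDA, THF, −78 °C (acid added to base); BrCCl2CCl2Br, −78 → 20 °C; aq HCl
Reagents that add atoms: 1,2-dibromo-1,1,2,2-tetrachloroethane, BrC(Cl)(Cl)C(Cl)(Cl)Br
Why: Directed ortho-metalation of an unprotected benzoic acid, in which the lithium carboxylate steers s-BuLi/TMEDA to C4', the only free position ortho to it (as known for 2-methoxybenzoic acids), and bromophilic attack of the aryllithium on the dibromide delivers the C4' bromine.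

Step 7
Reactants: 14 6-bromo-2-methoxy-3-(2-methoxyphenoxy)benzoic acid
Product: 15 6-bromo-2-hydroxy-3-(2-hydroxyphenoxy)benzoic acid
Conditions: BBr3 (5 equiv), CH2Cl2, −78 → 20 °C; H2O quench
Reagents that add atoms: none
Why: BBr3 cleaves both aryl methyl ethers (Lewis acid activation, SN2 attack of bromide on methyl), while the diaryl ether, the aryl bromide and the carboxyl are inert to it.

Step 8
Reactants: 15 6-bromo-2-hydroxy-3-(2-hydroxyphenoxy)benzoic acid
Product: 17 4,5,6-tribromo-2-(3,5-dibromo-2-hydroxyphenoxy)phenol, via tetrabromo salicylic acid 16 (not isolated)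
Conditions: Br2 (4.2 equiv), AcOH–H2O, 20 → 50 °C; aq NaHSO3 work-up
Reagents that add atoms: bromine, BrBr
Why: Electrophilic aromatic bromination fills the positions ortho and para to each free hydroxyl (C2 and C4 of ring A, C3' of ring B), and attack at C5', ortho to the C6' hydroxyl, is an ipso substitution that expels CO2 (bromodecarboxylation of a salicylic acid); the remaining hydrogens are all meta to a hydroxyl and are not reached by Br2 without a Lewis acid.

**Compound list**

1 | guaiacol (2-methoxyphenol) | COc1ccccc1O | starting material
2 | methyl 4-chloroacetoacetate | COC(=O)CC(=O)CCl | starting material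
3 | sodium 2-methoxyphenoxide | COc1ccccc1[O-].[Na+] | intermediate (not isolated)
4 | methyl 4-(2-methoxyphenoxy)-3-oxobutanoate | COC(=O)CC(=O)COc1ccccc1OC | intermediate
5 | methyl 4-(2-methoxyphenoxy)-3-(trimethylsilyloxy)but-2-enoate (E/Z mixture, geometry of no consequence) | COC(=O)C=C(O[Si](C)(C)C)COc1ccccc1OC | intermediate
6 | lithium 1-methoxy-4-(2-methoxyphenoxy)-3-(trimethylsilyloxy)buta-1,3-dien-1-olate | COC([O-])=CC(O[Si](C)(C)C)=COc1ccccc1OC.[Li+] | intermediate (not isolated)
7 | 1-methoxy-4-(2-methoxyphenoxy)-1,3-bis(trimethylsilyloxy)buta-1,3-diene (E/Z mixture, geometry of no consequence) | COC(O[Si](C)(C)C)=CC(O[Si](C)(C)C)=COc1ccccc1OC | intermediate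
8 | 1,1,3,3-tetramethoxypropane | COC(OC)CC(OC)OC | starting material
9 | methyl 5,7,7-trimethoxy-4-(2-methoxyphenoxy)-3-(trimethylsilyloxy)hept-2-enoate (open-chain adduct, drawn as the silyl enol ether; mixture of diastereomers) | COC(=O)C=C(O[Si](C)(C)C)C(Oc1ccccc1OC)C(OC)CC(OC)OC | intermediate (not isolated)
10 | methyl 2-hydroxy-3-(2-methoxyphenoxy)benzoate | COC(=O)c1cccc(Oc2ccccc2OC)c1O | intermediate
11 | methyl 2-methoxy-3-(2-methoxyphenoxy)benzoate | COC(=O)c1cccc(Oc2ccccc2OC)c1OC | intermediate (not isolated)
12 | 2-methoxy-3-(2-methoxyphenoxy)benzoic acid | OC(=O)c1cccc(Oc2ccccc2OC)c1OC | intermediate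
13 | lithium 6-lithio-2-methoxy-3-(2-methoxyphenoxy)benzoate | [Li]OC(=O)c1c([Li])ccc(Oc2ccccc2OC)c1OC | intermediate (not isolated)
14 | 6-bromo-2-methoxy-3-(2-methoxyphenoxy)benzoic acid | OC(=O)c1c(Br)ccc(Oc2ccccc2OC)c1OC | intermediate
15 | 6-bromo-2-hydroxy-3-(2-hydroxyphenoxy)benzoic acid | OC(=O)c1c(Br)ccc(Oc2ccccc2O)c1O | intermediate
16 | 5,6-dibromo-3-(3,5-dibromo-2-hydroxyphenoxy)-2-hydroxybenzoic acid | OC(=O)c1c(Br)c(Br)cc(Oc2cc(Br)cc(Br)c2O)c1O | intermediate (not isolated)
17 | 4,5,6-tribromo-2-(3,5-dibromo-2-hydroxyphenoxy)phenol | Oc1c(Br)cc(Br)cc1Oc1cc(Br)c(Br)c(Br)c1O | target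

**Step count**

Total steps: 8. Longest linear sequence: 8 steps (1 and 2 to 17).

**Steps most likely to fail**

Step 6. The lithiation may lose regiocontrol: deprotonation ortho to the ring A methoxy or ortho to the ether oxygen could compete, and s-BuLi could add to the carboxylate or displace the ortho methoxy group. The fallback replaces lithiation by transition-metal C-H borylation. It sets out from ester 11, isolated by stopping step 5 before the hydroxide is added. Ester-directed ortho C-H borylation ([Ir(OMe)(cod)]2, P[3,5-(CF3)2C6H3]3, B2pin2, octane, 80 °C) should give methyl 2-methoxy-3-(2-methoxyphenoxy)-6-(4,4,5,5-tetramethyl-1,3,2-dioxaborolan-2-yl)benzoate F1. Bromodeboronation with CuBr2 in MeOH–H2O at 80 °C should give methyl 6-bromo-2-methoxy-3-(2-methoxyphenoxy)benzoate F2, and KOH in aqueous DMSO should cleave the hindered ester, coming back to the route at 14.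

Step 4. The second C-C bond formation may lag behind hydrolysis of the diene or oligomerisation of the ionised acetal, so that little arene forms. The fallback gives up the de novo construction of ring B and makes the diaryl ether by Ullmann coupling. It sets out from guaiacol 1 and purchased methyl 3-bromo-2-methoxybenzoate F3 (CuI, N,N-dimethylglycine, Cs2CO3, dioxane, 90 °C) and comes back to the route at 11, which is then saponified as in the second stage of step 5.

Step 8. Ring bromination may outrun the ipso substitution so that the sequence stalls at the tetrabromo acid, or excess bromine may over-oxidise the phenols to bromodienones. The fallback removes the carboxyl before any bromine is added, so the last step is plain phenol bromination. It sets out from 14. Protodecarboxylation of this 2,6-disubstituted benzoic acid (Ag2CO3 cat., AcOH, DMSO, 120 °C) should give 4-bromo-2-methoxy-1-(2-methoxyphenoxy)benzene F4. BBr3 in CH2Cl2 should give 5-bromo-2-(2-hydroxyphenoxy)phenol F5, and Br2 (4 equiv) in AcOH should brominate ortho and para to both hydroxyls, coming back to the route at 17.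

**Further compounds**

F1 | step 6 | methyl 2-methoxy-3-(2-methoxyphenoxy)-6-(4,4,5,5-tetramethyl-1,3,2-dioxaborolan-2-yl)benzoate | COC(=O)c1c(B2OC(C)(C)C(C)(C)O2)ccc(Oc2ccccc2OC)c1OC
F2 | step 6 | methyl 6-bromo-2-methoxy-3-(2-methoxyphenoxy)benzoate | COC(=O)c1c(Br)ccc(Oc2ccccc2OC)c1OC
F3 | step 4 | methyl 3-bromo-2-methoxybenzoate (purchased) | COC(=O)c1cccc(Br)c1OC
F4 | step 8 | 4-bromo-2-methoxy-1-(2-methoxyphenoxy)benzene | COc1cc(Br)ccc1Oc1ccccc1OC
F5 | step 8 | 5-bromo-2-(2-hydroxyphenoxy)phenol | Oc1cc(Br)ccc1Oc1ccccc1O
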